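**Strategy.** Ring A (C1, C2, C3, C4, C5, C10) is opened at C3–C4. The quaternary C4, with its equatorial C18 carboxyl and axial methyl, is traced to a trans-fused δ-lactone that ties C18 through oxygen to the allylic carbinol C1, whose vinyl group lies cis to the C10 methyl. An Ireland–Claisen shift of the lactone silyl ketene acetal forms C3–C4, breaks C1–O, closes ring A and fixes C4 in one operation. The precursor is a 1-vinyl keto lactone on ring B; its C9 ketone, masked in the flask as an enol silane, later takes up the citronellol-derived side chain and leads to the C8 methylene.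

Key step: step 7

**Remarks on the chemistry**
- Labdane numbering is used for all ring compounds (C18 = carboxyl carbon on C4, C19 = methyl on C4, C20 = methyl on C10); α is the face of H5, β the face of C20.
- Assumption: the (S)-oxazaborolidinium catalyst of step 2 is taken to deliver the nucleophile to the face of C5 drawn; if its sense is the opposite, the antipodal catalyst is used.
- The vinyl group is carried as a silylalkyne until step 6, so that C1 is set by a reagent-controlled ynone reduction (steps 3 and 4) and not by the diastereoselectivity of an aldol addition.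
- C4 is an inconsequential epimer mixture in 5–11; both epimers converge in step 7.
- C9 stays a free ketone and is masked only inside step 7.
- (S)-Citronellol holds one carbon more than C11–C15 need; step 13 removes it.

**Route**

Step 1
Reactants: 1 methyl propanoate
Product: 2 (1-methoxyprop-1-enyloxy)trimethylsilane
Conditions: LiN(iPr)2, THF, −78 °C; then Me3SiCl, −78 °C → rt
Reagents that add atoms: chlorotrimethylsilane, C[Si](C)(C)Cl
Why: Kinetic ester enolisation followed by O-silylation gives the silyl ketene acetal; its E/Z ratio is immaterial because the C4 centre it creates is re-enolised in step 7.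

Step 2
Reactants: 2 (1-methoxyprop-1-enyloxy)trimethylsilane; 3 2-methylcyclohex-2-en-1-one; 4 3-(trimethylsilyl)prop-2-ynal
Product: 6 methyl 2-[(1S,2R)-2-[1-hydroxy-3-(trimethylsilyl)prop-2-ynyl]-2-methyl-3-oxocyclohexyl]propanoate, via silyl enol ether 5 (not isolated)
Conditions: 2, 3, (S)-o-tolyl-CBS oxazaborolidine·HNTf2 (20 mol%), Ph3PO (25 mol%), PhMe, −20 °C; then 4, BF3·OEt2, CH2Cl2, −78 °C; aq. NaHCO3
Reagents that add atoms: none
Why: A Mukaiyama–Michael addition under chiral oxazaborolidinium catalysis sets C5 by catalyst control and leaves the C9–C10 enol silane, which then undergoes a BF3-mediated Mukaiyama aldol addition at C10 on the face opposite the pseudoaxial C5 side chain (trans C5/C10); C1 and C4 are left as mixtures because C1 is reset in steps 3 and 4 and C4 in step 7.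

Step 3
Reactants: 6 aldol adduct (hydroxy keto ester)
Product: 7 methyl 2-[(1S,2S)-2-methyl-3-oxo-2-[3-(trimethylsilyl)prop-2-ynoyl]cyclohexyl]propanoate
Conditions: Dess–Martin periodinane, CH2Cl2, 0 °C → rt
Reagents that add atoms: none
Why: Dess–Martin oxidation of the propargylic alcohol gives the ynone and thereby erases the uncontrolled C1 centre; the quaternary C10 prevents enolisation between the two carbonyl groups.

Step 4
Reactants: 7 ynone diketo ester
Product: 9 (1R,4aS,8aR)-4,8a-dimethyl-1-[2-(trimethylsilyl)ethynyl]hexahydro-1H-isochromene-3,8-dione, via hydroxy ester 8 (not isolated)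
Conditions: Ru[(R,R)-TsDPEN](p-cymene) (2 mol%), iPrOH, rt; then PPTS (cat.), PhH, 70 °C
Reagents that add atoms: none
Why: Noyori asymmetric transfer hydrogenation reduces only the ynone carbonyl and sets C1 as the (R)-carbinol by catalyst control (the alkynyl group takes the place of the aryl group of aryl ketones), and acid-catalysed lactonisation onto C18 with retention at C1 closes the trans-fused δ-lactone with the alkynyl group cis to the C10 methyl; any material of the antipodal ring series becomes a diastereomeric lactone and is removed by chromatography.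

Step 5
Reactants: 9 silylalkynyl keto lactone
Product: 10 (1S,4aS,8aR)-1-ethynyl-4,8a-dimethylhexahydro-1H-isochromene-3,8-dione
Conditions: Bu4NF, AcOH, THF, 0 °C
Reagents that add atoms: none
Why: Fluoride-induced protodesilylation of the alkynylsilane, buffered by acetic acid so that lactone and ketone are left alone; the change of the C1 descriptor is formal only.

Step 6
Reactants: 10 ethynyl keto lactone
Product: 11 (1S,4aS,8aR)-1-ethenyl-4,8a-dimethylhexahydro-1H-isochromene-3,8-dione
Conditions: H2 (1 atm), Pd/CaCO3 poisoned with Pb(OAc)2, quinoline, EtOAc, rt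
Reagents that add atoms: none
Why: Lindlar semihydrogenation of the terminal alkyne stops at the vinyl group and touches no stereocentre.

Step 7
Reactants: 11 1β-vinyl keto lactone
Product: 14 (1R,4aS,8aR)-1,4a-dimethyl-5-oxo-1,2,4a,5,6,7,8,8a-octahydronaphthalene-1-carboxylic acid, via silyl ketene acetal 12 (not isolated), via silyl ester 13 (not isolated)
Conditions: LiN(iPr)2 (3 equiv), Me3SiCl (6 equiv), Et3N, THF, −78 °C → rt; PhMe, 105 °C; then 1 M HCl, THF, rt
Reagents that add atoms: none
Why: Double deprotonation with silyl chloride present gives the C8–C9 enol silane, which masks the ketone in the flask, and the cyclic silyl ketene acetal (C4=C18), whose single geometry is imposed by the lactone ring; on heating, the vinyl terminus C3 bonds to C4 as C1–O breaks in a concerted [3,3] shift, the Ireland–Claisen rearrangement of 1-vinyl lactone ketene acetals being the known reaction type. Ring A (C1, C2, C3, C4, C5, C10) closes by this sigmatropic C3–C4 bond formation through a boat, bicyclo[2.2.2]octane-like transition state in which the lactone ring is the boat and C2–C3 the bridge, the ring oxygen being expelled as the carboxylate. The only new stereocentre, C4, is controlled by C1: the vinyl group lies on the face of the C10 methyl, so C3 reaches C4 from the β face, the former lactone carbonyl C18 ends α (equatorial, on the side of H5) and the C4 methyl β (axial). The step needs full enolisation at C4 without acyl transfer to O9 or C-silylation, which the internal silyl chloride quench secures, and both C4 epimers of 11 converge on the same ketene acetal. Acid work-up cleaves the silyl ester and the enol silane to give keto acid 14.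

Step 8
Reactants: 14 octalin keto acid
Product: 15 2-(trimethylsilyl)ethyl (1R,4aS,8aR)-1,4a-dimethyl-5-oxo-1,2,4a,5,6,7,8,8a-octahydronaphthalene-1-carboxylate
Conditions: Me3SiCH2CH2OH, PPh3, iPrO2CN=NCO2iPr (DIAD), THF, 0 °C → rt
Reagents that add atoms: 2-(trimethylsilyl)ethanol, C[Si](C)(C)CCO
Why: Mitsunobu esterification: the carboxylate attacks the primary carbon of the activated alcohol, so the hindrance of the tertiary acid does not matter, and the resulting ester, which has no α-hydrogen, is stable to the bases used later.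

Step 9
Reactants: 15 octalin keto ester
Product: 16 2-(trimethylsilyl)ethyl (1R,4aS,8aR)-1,4a-dimethyl-5-oxodecahydronaphthalene-1-carboxylate
Conditions: H2 (1 atm), Pd/C, EtOAc, rt
Reagents that add atoms: none
Why: Heterogeneous hydrogenation saturates the cis-disubstituted C1–C2 alkene, while ketone and ester are inert under these conditions; no stereocentre is created.

Step 10
Reactants: 16 decalone ester
Product: 17 2-(trimethylsilyl)ethyl (1R,4aS,8aR)-1,4a-dimethyl-5-(trifluoromethylsulfonyloxy)-1,2,3,4,4a,7,8,8a-octahydronaphthalene-1-carboxylate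
Conditions: KN(SiMe3)2, THF, −78 °C; then PhNTf2, −78 → 0 °C
Reagents that add atoms: N-phenylbis(trifluoromethanesulfonimide), O=S(=O)(N(c1ccccc1)S(=O)(=O)C(F)(F)F)C(F)(F)F
Why: The ketone can only enolise toward C8 because C10 is quaternary, and O-sulfonylation of the potassium enolate gives the C8–C9 enol triflate without touching a stereocentre.

Step 11
Reactants: 18 (S)-citronellol
Product: 19 (S)-tert-butyl[(3,7-dimethyloct-6-enyl)oxy]diphenylsilane
Conditions: tBuPh2SiCl, imidazole, DMF, rt
Reagents that add atoms: tert-butyl(chloro)diphenylsilane, CC(C)(C)[Si](Cl)(c1ccccc1)c1ccccc1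
Why: Imidazole-promoted silylation protects the primary alcohol (the future C15 oxygen) through the oxidative and organometallic steps; the C13 stereocentre is untouched.

Step 12
Reactants: 19 citronellol silyl ether
Product: 20 (S)-6-(tert-butyldiphenylsilyloxy)-4-methylhexanoic acid
Conditions: RuCl3 (cat.), NaIO4, EtOAc/MeCN/H2O, rt
Reagents that add atoms: sodium periodate, [Na+].[O-]I(=O)(=O)=O
Why: RuO4 generated in the flask cleaves the trisubstituted alkene oxidatively to the carboxylic acid and acetone (ruthenium-catalysed periodate cleavage), leaving the silyl ether and the stereocentre intact.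

Step 13
Reactants: 20 silyloxy acid
Product: 21 (R)-tert-butyl[(5-iodo-3-methylpentyl)oxy]diphenylsilane
Conditions: PhI(OAc)2, iodine, cyclohexane, hν (tungsten lamp), reflux
Reagents that add atoms: iodine, [I][I]
Why: Hunsdiecker-type iododecarboxylation: the acyl hypoiodite loses CO2 and the primary radical is captured by iodine faster than it can rearrange, which excises the surplus carbon and installs the halide for zinc insertion (the change of descriptor is formal only).

Step 14
Reactants: 17 enol triflate; 21 side-chain iodide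
Product: 23 2-(trimethylsilyl)ethyl (13S)-15-(tert-butyldiphenylsilyloxy)-17-norlabd-8-en-18-oate, via alkylzinc iodide 22 (not isolated)
Conditions: 21, Zn dust (activated by BrCH2CH2Br and Me3SiCl), LiCl, THF, 40 °C; then 17, PdCl2(dppf) (5 mol%), THF, 60 °C
Reagents that add atoms: none
Why: Zinc inserts into the primary C–I bond and the alkylzinc iodide couples with the enol triflate under palladium catalysis (Negishi coupling of an sp3 zinc reagent with an alkenyl triflate); the wide-bite-angle dppf ligand favours reductive elimination over β-hydride elimination and C13 is not involved.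

Step 15
Reactants: 23 8-ene coupling product
Product: 25 2-(trimethylsilyl)ethyl (13S)-15-(tert-butyldiphenylsilyloxy)-8α-hydroxy-17-norlabdan-18-oate, via alkylborane 24 (not isolated)
Conditions: BH3·SMe2, THF, 0 °C → rt; then NaOH, H2O2, 0 °C → rt
Reagents that add atoms: hydrogen peroxide, OO
Why: Hydroboration–oxidation: boron adds to the less substituted C8 and hydrogen to C9 in a syn fashion on the α face, opposite the axial C10 methyl (the behaviour of 9(11)-ene steroids), which sets 9α-H, and oxidation with retention gives the 8α-alcohol.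

Step 16
Reactants: 25 8α-alcohol
Product: 26 2-(trimethylsilyl)ethyl (13S)-15-(tert-butyldiphenylsilyloxy)-8-oxo-17-norlabdan-18-oate
Conditions: Dess–Martin periodinane, CH2Cl2, rt
Reagents that add atoms: none
Why: Dess–Martin oxidation to the C8 ketone; C9 already holds its equatorial side chain, the thermodynamically preferred arrangement, so enolisation cannot invert it.

Step 17
Reactants: 26 C8 ketone
Product: 27 2-(trimethylsilyl)ethyl (13S)-15-(tert-butyldiphenylsilyloxy)labd-8(17)-en-18-oate
Conditions: Ph3PCH3Br, KOtBu, THF, 0 °C; then 26, rt → 60 °C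
Reagents that add atoms: methyltriphenylphosphonium bromide, C[P+](c1ccccc1)(c1ccccc1)c1ccccc1.[Br-]
Why: Wittig methylenation converts the ring ketone into the exocyclic C8–C17 alkene; the small non-stabilised ylide tolerates the α-branch and C9 remains in its stable configuration.

Step 18
Reactants: 27 doubly protected labdenoate
Product: 28 (13S)-15-hydroxylabd-8(17)-en-18-oic acid
Conditions: Bu4NF, THF, rt → 40 °C; then cold 0.5 M HCl
Reagents that add atoms: none
Why: Fluoride attacks silicon in both protecting groups: the silyl ether is cleaved to the C15 alcohol and the 2-(trimethylsilyl)ethyl ester fragments to ethene and the carboxylate (β-elimination), a cleavage that is indifferent to the hindrance around C18.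

Step 19
Reactants: 28 hydroxy acid
Product: 29 (13S)-15-acetoxylabd-8(17)-en-18-oic acid (target)
Conditions: Ac2O, pyridine, DMAP (cat.), CH2Cl2, 0 °C → rt; then aq. NaHCO3/THF, acidify to pH 3
Reagents that add atoms: acetic anhydride, CC(=O)OC(C)=O
Why: Acetylation of the primary alcohol under nucleophilic catalysis; the hindered tertiary acid at most forms a mixed anhydride, which the bicarbonate work-up hydrolyses, giving the target.

**Compound list**

1 | methyl propanoate | CCC(=O)OC | starting material
2 | (1-methoxyprop-1-enyloxy)trimethylsilane (E/Z mixture) | CC=C(OC)O[Si](C)(C)C | intermediate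
3 | 2-methylcyclohex-2-en-1-one | CC1=CCCCC1=O | starting material
4 | 3-(trimethylsilyl)prop-2-ynal | C[Si](C)(C)C#CC=O | starting material
5 | methyl 2-[(1S)-2-methyl-3-(trimethylsilyloxy)cyclohex-2-en-1-yl]propanoate (propanoate C2 unassigned) | COC(=O)C(C)[C@@H]1CCCC(O[Si](C)(C)C)=C1C | intermediate
6 | methyl 2-[(1S,2R)-2-[1-hydroxy-3-(trimethylsilyl)prop-2-ynyl]-2-methyl-3-oxocyclohexyl]propanoate (carbinol and propanoate C2 as epimer mixtures) | C[Si](C)(C)C#CC(O)[C@]1(C)C(=O)CCC[C@H]1C(C)C(=O)OC | intermediate
7 | methyl 2-[(1S,2S)-2-methyl-3-oxo-2-[3-(trimethylsilyl)prop-2-ynoyl]cyclohexyl]propanoate | C[Si](C)(C)C#CC(=O)[C@]1(C)C(=O)CCC[C@H]1C(C)C(=O)OC | intermediate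
8 | methyl 2-[(1S,2R)-2-[(1R)-1-hydroxy-3-(trimethylsilyl)prop-2-ynyl]-2-methyl-3-oxocyclohexyl]propanoate | C[Si](C)(C)C#C[C@H](O)[C@]1(C)C(=O)CCC[C@H]1C(C)C(=O)OC | intermediate
9 | (1R,4aS,8aR)-4,8a-dimethyl-1-[2-(trimethylsilyl)ethynyl]hexahydro-1H-isochromene-3,8-dione (trans-fused δ-lactone; alkynyl cis to the angular methyl; C4 epimers) | C[Si](C)(C)C#C[C@@H]1OC(=O)C(C)[C@@H]2CCCC(=O)[C@@]12C | intermediate
10 | (1S,4aS,8aR)-1-ethynyl-4,8a-dimethylhexahydro-1H-isochromene-3,8-dione (C4 epimers) | C#C[C@@H]1OC(=O)C(C)[C@@H]2CCCC(=O)[C@@]12C | intermediate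
11 | (1S,4aS,8aR)-1-ethenyl-4,8a-dimethylhexahydro-1H-isochromene-3,8-dione (1β-vinyl, 5α-H, 10β-methyl in labdane terms; C4 epimers; key-step precursor) | C=C[C@@H]1OC(=O)C(C)[C@@H]2CCCC(=O)[C@@]12C | intermediate
12 | bis-silyl derivative of 11: lactone trimethylsilyl ketene acetal (C4=C18) and C8–C9 trimethylsilyl enol ether | C=C[C@@H]1OC(O[Si](C)(C)C)=C(C)[C@@H]2CCC=C(O[Si](C)(C)C)[C@@]12C | intermediate
13 | trimethylsilyl ester of 14 carrying the C8–C9 trimethylsilyl enol ether | C=1CC[C@@H]2[C@](C)(C=CC[C@@]2(C)C(=O)O[Si](C)(C)C)C=1O[Si](C)(C)C | intermediate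
14 | (1R,4aS,8aR)-1,4a-dimethyl-5-oxo-1,2,4a,5,6,7,8,8a-octahydronaphthalene-1-carboxylic acid (4α-CO2H, 4β-CH3, 5α-H, 10β-CH3, C1–C2 alkene, C9 ketone; key-step product) | C1CC[C@@H]2[C@](C)(C=CC[C@@]2(C)C(=O)O)C1=O | intermediate
15 | 2-(trimethylsilyl)ethyl (1R,4aS,8aR)-1,4a-dimethyl-5-oxo-1,2,4a,5,6,7,8,8a-octahydronaphthalene-1-carboxylate | C1CC[C@@H]2[C@](C)(C=CC[C@@]2(C)C(=O)OCC[Si](C)(C)C)C1=O | intermediate
16 | 2-(trimethylsilyl)ethyl (1R,4aS,8aR)-1,4a-dimethyl-5-oxodecahydronaphthalene-1-carboxylate | C1CC[C@@H]2[C@](C)(CCC[C@@]2(C)C(=O)OCC[Si](C)(C)C)C1=O | intermediate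
17 | 2-(trimethylsilyl)ethyl (1R,4aS,8aR)-1,4a-dimethyl-5-(trifluoromethylsulfonyloxy)-1,2,3,4,4a,7,8,8a-octahydronaphthalene-1-carboxylate | C=1CC[C@@H]2[C@](C)(CCC[C@@]2(C)C(=O)OCC[Si](C)(C)C)C=1OS(=O)(=O)C(F)(F)F | intermediate
18 | (S)-citronellol, (3S)-3,7-dimethyloct-6-en-1-ol | OCC[C@@H](C)CCC=C(C)C | starting material
19 | (S)-tert-butyl[(3,7-dimethyloct-6-enyl)oxy]diphenylsilane | CC(C)(C)[Si](c1ccccc1)(c1ccccc1)OCC[C@@H](C)CCC=C(C)C | intermediate
20 | (S)-6-(tert-butyldiphenylsilyloxy)-4-methylhexanoic acid | CC(C)(C)[Si](c1ccccc1)(c1ccccc1)OCC[C@@H](C)CCC(=O)O | intermediate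
21 | (R)-tert-butyl[(5-iodo-3-methylpentyl)oxy]diphenylsilane | CC(C)(C)[Si](c1ccccc1)(c1ccccc1)OCC[C@@H](C)CCI | intermediate
22 | [(R)-5-(tert-butyldiphenylsilyloxy)-3-methylpentyl]zinc iodide | CC(C)(C)[Si](c1ccccc1)(c1ccccc1)OCC[C@@H](C)CC[Zn]I | intermediate
23 | 2-(trimethylsilyl)ethyl (13S)-15-(tert-butyldiphenylsilyloxy)-17-norlabd-8-en-18-oate | C=1CC[C@@H]2[C@](C)(CCC[C@@]2(C)C(=O)OCC[Si](C)(C)C)C=1CC[C@H](C)CCO[Si](c1ccccc1)(c1ccccc1)C(C)(C)C | intermediate
24 | 8α-boryl-9α-H alkylborane from 23 | [BH2][C@@H]1CC[C@@H]2[C@](C)(CCC[C@@]2(C)C(=O)OCC[Si](C)(C)C)[C@H]1CC[C@H](C)CCO[Si](c1ccccc1)(c1ccccc1)C(C)(C)C | intermediate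
25 | 2-(trimethylsilyl)ethyl (13S)-15-(tert-butyldiphenylsilyloxy)-8α-hydroxy-17-norlabdan-18-oate (9α-H) | O[C@@H]1CC[C@@H]2[C@](C)(CCC[C@@]2(C)C(=O)OCC[Si](C)(C)C)[C@H]1CC[C@H](C)CCO[Si](c1ccccc1)(c1ccccc1)C(C)(C)C | intermediate
26 | 2-(trimethylsilyl)ethyl (13S)-15-(tert-butyldiphenylsilyloxy)-8-oxo-17-norlabdan-18-oate | O=C1CC[C@@H]2[C@](C)(CCC[C@@]2(C)C(=O)OCC[Si](C)(C)C)[C@H]1CC[C@H](C)CCO[Si](c1ccccc1)(c1ccccc1)C(C)(C)C | intermediate
27 | 2-(trimethylsilyl)ethyl (13S)-15-(tert-butyldiphenylsilyloxy)labd-8(17)-en-18-oate | C=C1CC[C@@H]2[C@](C)(CCC[C@@]2(C)C(=O)OCC[Si](C)(C)C)[C@H]1CC[C@H](C)CCO[Si](c1ccccc1)(c1ccccc1)C(C)(C)C | intermediate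
28 | (13S)-15-hydroxylabd-8(17)-en-18-oic acid | C=C1CC[C@@H]2[C@](C)(CCC[C@@]2(C)C(=O)O)[C@H]1CC[C@H](C)CCO | intermediate
29 | (4R,5R,9S,10R,13S)-15-acetoxylabd-8(17)-en-18-oic acid, CNP0401865.1 | C=C1CC[C@@H]2[C@](C)(CCC[C@@]2(C)C(=O)O)[C@H]1CC[C@H](C)CCOC(C)=O | target

**Step count.** Total: 19 steps. Longest linear sequence: 16 steps (steps 1–10, then 14–19); the side-chain branch (steps 11–13) joins at step 14.

**The three steps most likely to fail**

1. Step 7 (key step). Process at risk: with the C9 carbonyl free, enolisation toward C8 may be followed by transfer of the lactone acyl group to O9, or the double silylation may stay incomplete, so that the ketene acetal does not form cleanly. The fallback sets out from 11 and masks the ketone with a true protecting group before the rearrangement. 1,2-Bis(trimethylsilyloxy)ethane and Me3SiOTf (cat.) in CH2Cl2 at −78 → −20 °C give the dioxolane lactone F1. A single deprotonation (LiN(iPr)2, Me3SiCl, Et3N, THF, −78 °C) gives its silyl ketene acetal F2, which rearranges in PhMe at 105 °C to the silyl ester F3. Aqueous work-up gives the ketal acid F4, and 1 M HCl in acetone removes the dioxolane, so the route is rejoined at 14.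

2. Step 2. Process at risk: weak facial discrimination by the chiral Lewis acid on the α-methyl enone (low enantioselectivity), or slow turnover. The fallback sets out from 2, 3 and 4 and moves the enantiocontrol from the conjugate addition to the reduction. The Michael–aldol sequence is run with an achiral promoter (Me3SiOTf cat., CH2Cl2, −78 °C; then BF3·OEt2), which gives 5 and 6 together with the enantiomeric silyl enol ether F5 and the enantiomeric aldol adduct F6. Oxidation as in step 3 gives 7 and the enantiomeric ynone F7. The (R,R)-configured ruthenium catalyst of step 4 reduces both antipodes to (1R)-carbinols, 8 and the diastereomeric hydroxy ester F8, which lactonise to 9 and the diastereomeric lactone F9 (alkynyl group trans to the angular methyl). Chromatographic separation returns the route at 9, at the cost of half of the material.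

3. Step 17. Process at risk: enolisation of the hindered, α-branched C8 ketone by the basic ylide in place of addition, so that conversion stalls. The fallback sets out from 26 and uses a Peterson olefination: Me3SiCH2Li with CeCl3 (THF, −78 °C) adds to the ketone to give the β-hydroxysilane F10, and KH in THF induces syn-elimination to the exocyclic alkene, which rejoins the route at 27.

**Further compounds**

F1 | step 7 | dioxolane (C9 ketal) of vinyl lactone 11 (C4 epimers) | C=C[C@@H]1OC(=O)C(C)[C@@H]2CCCC3(OCCO3)[C@@]12C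
F2 | step 7 | trimethylsilyl ketene acetal of F1 | C=C[C@@H]1OC(O[Si](C)(C)C)=C(C)[C@@H]2CCCC3(OCCO3)[C@@]12C
F3 | step 7 | trimethylsilyl ester of the C9-ketal octalin acid | C1CC[C@@H]2[C@](C)(C=CC[C@@]2(C)C(=O)O[Si](C)(C)C)C13OCCO3
F4 | step 7 | C9-ketal octalin acid (dioxolane of 14) | C1CC[C@@H]2[C@](C)(C=CC[C@@]2(C)C(=O)O)C13OCCO3
F5 | step 2 | methyl 2-[(1R)-2-methyl-3-(trimethylsilyloxy)cyclohex-2-en-1-yl]propanoate (enantiomer of 5) | COC(=O)C(C)[C@H]1CCCC(O[Si](C)(C)C)=C1C
F6 | step 2 | methyl 2-[(1R,2S)-2-[1-hydroxy-3-(trimethylsilyl)prop-2-ynyl]-2-methyl-3-oxocyclohexyl]propanoate (enantiomer of 6) | C[Si](C)(C)C#CC(O)[C@@]1(C)C(=O)CCC[C@@H]1C(C)C(=O)OC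
F7 | step 2 | methyl 2-[(1R,2R)-2-methyl-3-oxo-2-[3-(trimethylsilyl)prop-2-ynoyl]cyclohexyl]propanoate (enantiomer of 7) | C[Si](C)(C)C#CC(=O)[C@@]1(C)C(=O)CCC[C@@H]1C(C)C(=O)OC
F8 | step 2 | methyl 2-[(1R,2S)-2-[(1R)-1-hydroxy-3-(trimethylsilyl)prop-2-ynyl]-2-methyl-3-oxocyclohexyl]propanoate (diastereomer of 8) | C[Si](C)(C)C#C[C@H](O)[C@@]1(C)C(=O)CCC[C@@H]1C(C)C(=O)OC
F9 | step 2 | (1R,4aR,8aS)-4,8a-dimethyl-1-[2-(trimethylsilyl)ethynyl]hexahydro-1H-isochromene-3,8-dione (diastereomer of 9) | C[Si](C)(C)C#C[C@@H]1OC(=O)C(C)[C@H]2CCCC(=O)[C@]12C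
F10 | step 17 | 2-(trimethylsilyl)ethyl (13S)-15-(tert-butyldiphenylsilyloxy)-8-hydroxy-8-(trimethylsilylmethyl)-17-norlabdan-18-oate (C8 epimers) | C[Si](C)(C)CC1(O)CC[C@@H]2[C@](C)(CCC[C@@]2(C)C(=O)OCC[Si](C)(C)C)[C@H]1CC[C@H](C)CCO[Si](c1ccccc1)(c1ccccc1)C(C)(C)C
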